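**Plan**

- The retrosynthesis first removes the four phenol acetals, then cuts both aryl C–O ester bonds at C1 and C2 of the central ring in one operation, giving a 3,6-diaryl-4,5-dioxygenated benzyne and the symmetrical diacyl peroxide of the side-chain acid; further cuts are one acyl C–O bond of the peroxide (peroxy acid plus acid), the C2=C3 alkene of the acid and the two biaryl bonds.
- What makes this possible: C1 and C2 of the central benzene ring are adjacent, carry the same (2Z,4S,5S)-4,5-epoxyhex-2-enoyloxy group, and are related by a twofold axis that bisects the C1–C2 and C4–C5 bonds, with an aryl ring at C3 and at C6. An aryne C1≡C2 can take up exactly this pattern from a symmetrical peroxide.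
- Forward, arene part: 4,5-dibromoveratrole is iodinated at C3 and C6, coupled twice at the iodides (Suzuki–Miyaura), changed from methyl ethers to 1-ethoxyethyl acetals, and one bromine is turned into OH, the other into SiMe3 by retro-Brook shift, before triflation.
- Forward, side chain and end: Sharpless epoxidation of (E)-crotyl alcohol (the only ring formed in the route), oxidation with Z-olefination and saponification; one portion of the salt is perhydrolysed to the peroxy acid, which is acylated by a second portion to give the peroxide; then aryne bis-acyloxylation and acetal removal.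
- Stereochemistry: C4 and C5 of each side chain (S,S) come from the Sharpless epoxidation with L-(+)-DIPT, the Z-alkene from the Still–Gennari olefination; both are carried unchanged.
- The phenols are protected as acetals and not as silyl ethers because the aryne is released with fluoride.

Key step: step 12

Remark: the four 1-ethoxyethyl acetal carbons form without control, so compounds 6–12, 22–24 and F1 are mixtures of acetal epimers (acetal centres left undefined in the SMILES); all converge on one compound when the acetals are removed.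

**Route**

Step 1
Reactants: 1 4,5-dibromoveratrole (1,2-dibromo-4,5-dimethoxybenzene)
Product: 2 1,2-dibromo-3,6-diiodo-4,5-dimethoxybenzene
Conditions: NIS (2.4 equiv), CF3SO3H, CH2Cl2, 0 °C → rt
Reagents that add atoms: N-iodosuccinimide, O=C1CCC(=O)N1I
Why: Electrophilic aromatic iodination; acid-activated NIS is strong enough for the dibrominated ring, and C3 and C6, each ortho to a methoxy group, are the only positions left.

Step 2
Reactants: 2 1,2-dibromo-3,6-diiodo-4,5-dimethoxybenzene; 3 4-methoxyphenylboronic acid (2.2 equiv)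
Product: 4 1,2-dibromo-4,5-dimethoxy-3,6-bis(4-methoxyphenyl)benzene
Conditions: Pd(PPh3)4 (5 mol %), K2CO3, toluene/EtOH/H2O, 80 °C
Reagents that add atoms: none
Why: Twofold Suzuki–Miyaura coupling; zerovalent palladium inserts into the C–I bonds much faster than into the flanked C–Br bonds, so both aryl groups should enter at C3 and C6 and both bromines should be kept.

Step 3
Reactants: 4 1,2-dibromo-4,5-dimethoxy-3,6-bis(4-methoxyphenyl)benzene
Product: 5 4,5-dibromo-3,6-bis(4-hydroxyphenyl)benzene-1,2-diol
Conditions: BBr3 (6 equiv), CH2Cl2, −78 °C → rt; H2O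
Reagents that add atoms: none
Why: Lewis-acid cleavage of all four aryl methyl ethers (BBr3 demethylation); the aryl bromides are inert.

Step 4
Reactants: 5 4,5-dibromo-3,6-bis(4-hydroxyphenyl)benzene-1,2-diol
Product: 6 1,2-dibromo-4,5-bis(1-ethoxyethoxy)-3,6-bis[4-(1-ethoxyethoxy)phenyl]benzene
Conditions: ethyl vinyl ether (excess), PPTS (pyridinium p-toluenesulfonate, cat.), CH2Cl2/THF, rt
Reagents that add atoms: ethyl vinyl ether, C=COCC
Why: Acid-catalysed addition of the phenols to the vinyl ether (acetal protection) should give 1-ethoxyethyl ethers that are inert to fluoride, organometallic reagents and base and are small enough for the flanked catechol oxygens.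

Step 5
Reactants: 6 1,2-dibromo-4,5-bis(1-ethoxyethoxy)-3,6-bis[4-(1-ethoxyethoxy)phenyl]benzene
Product: 9 2-bromo-4,5-bis(1-ethoxyethoxy)-3,6-bis[4-(1-ethoxyethoxy)phenyl]phenol, via arylmagnesium chloride 7 (not isolated), via dimethyl arylboronate 8 (not isolated)
Conditions: i-PrMgCl·LiCl (1.1 equiv), THF, −15 → 0 °C; B(OMe)3, −78 °C → rt; H2O2, NaOH, H2O, 0 °C
Reagents that add atoms: hydrogen peroxide, OO
Why: Bromine–magnesium exchange should stop after one bromine because the aryl Grignard formed is electron-rich and the ortho-bromoarylmagnesium is stable below 0 °C; borylation and alkaline peroxide oxidation (boron-to-oxygen 1,2-shift) then give the phenol while the acetals stay intact.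

Step 6
Reactants: 9 2-bromo-4,5-bis(1-ethoxyethoxy)-3,6-bis[4-(1-ethoxyethoxy)phenyl]phenol
Product: 12 4,5-bis(1-ethoxyethoxy)-3,6-bis[4-(1-ethoxyethoxy)phenyl]-2-(trimethylsilyl)phenyl trifluoromethanesulfonate, via aryl trimethylsilyl ether 10 (not isolated), via lithium 2-silylphenoxide 11 (not isolated)
Conditions: (Me3Si)2NH, THF, 65 °C; evaporate; n-BuLi, THF, −78 °C; Tf2O (1.05 equiv), −78 → 0 °C
Reagents that add atoms: hexamethyldisilazane, C[Si](C)(C)N[Si](C)(C)C; trifluoromethanesulfonic anhydride, O=S(=O)(OS(=O)(=O)C(F)(F)F)C(F)(F)F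
Why: O-silylation, bromine–lithium exchange and anionic 1,3 O-to-C silyl migration (retro-Brook rearrangement) place the trimethylsilyl group on carbon, and triflation of the lithium phenoxide, far faster at −78 °C than any attack of the anhydride on the acetals, completes the standard sequence to an ortho-silylaryl triflate.

Step 7
Reactants: 13 (E)-crotyl alcohol
Product: 14 [(2S,3S)-3-methyloxiran-2-yl]methanol
Conditions: Ti(OiPr)4 (5 mol %), L-(+)-DIPT (6 mol %), t-BuOOH, 4 Å MS, CH2Cl2, −20 °C
Reagents that add atoms: tert-butyl hydroperoxide, CC(C)(C)OO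
Why: Sharpless asymmetric epoxidation; the titanium complex of the L-(+)-tartrate delivers oxygen to the alkene face that gives the (2S,3S)-epoxide, and the trans relation of the two new stereocentres follows from the E-alkene.

Step 8
Reactants: 14 [(2S,3S)-3-methyloxiran-2-yl]methanol
Product: 16 methyl (2Z,4S,5S)-4,5-epoxyhex-2-enoate, via epoxy aldehyde 15 (not isolated)
Conditions: Dess–Martin periodinane, NaHCO3, CH2Cl2, 0 °C; filtrate added to (CF3CH2O)2P(O)CH2CO2Me, KN(SiMe3)2, 18-crown-6, THF, −78 °C
Reagents that add atoms: methyl bis(2,2,2-trifluoroethyl)phosphonoacetate, COC(=O)CP(=O)(OCC(F)(F)F)OCC(F)(F)F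
Why: Dess–Martin oxidation followed by Still–Gennari olefination, in which the electron-poor phosphonate with a crown-complexed potassium ion eliminates from the kinetic adduct to give the Z-enoate; the volatile aldehyde is used in solution and its epoxide carbons do not epimerise.

Step 9
Reactants: 16 methyl (2Z,4S,5S)-4,5-epoxyhex-2-enoate
Product: 17 lithium (2Z,4S,5S)-4,5-epoxyhex-2-enoate
Conditions: LiOH·H2O (1.0 equiv), THF/H2O, 0 °C; lyophilise
Reagents that add atoms: lithium hydroxide, [Li+].[OH-]
Why: Ester saponification at 0 °C with one equivalent of hydroxide; the product is kept as the salt because the free Z-epoxy acid can lactonise onto its own epoxide.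

Step 10
Reactants: 17 lithium (2Z,4S,5S)-4,5-epoxyhex-2-enoate (first portion)
Product: 19 (2Z,4S,5S)-4,5-epoxyhex-2-eneperoxoic acid, via mixed carbonic anhydride 18 (not isolated)
Conditions: i-BuOCOCl (1.0 equiv), THF, −20 °C; then H2O2 (35 % aq, 5 equiv), K2HPO4/KH2PO4 buffer (pH 8), 0 °C, 15 min; adjust to pH 5 (KH2PO4), extract Et2O, dry (MgSO4), keep as a cold titrated solution
Reagents that add atoms: hydrogen peroxide, OO
Why: Perhydrolysis of a mixed carbonic anhydride (nucleophilic acyl substitution by hydroperoxide): the carboxylate is activated by the chloroformate without being protonated, and the alpha-effect nucleophile, used in excess so that the peroxy acid is not acylated further, attacks the enoyl carbonyl, while the electron-poor Z-alkene and the epoxide should survive the brief, weakly basic treatment at 0 °C.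

Step 11
Reactants: 19 (2Z,4S,5S)-4,5-epoxyhex-2-eneperoxoic acid (1.0 equiv); 17 lithium (2Z,4S,5S)-4,5-epoxyhex-2-enoate (second portion, 1.0 equiv)
Product: 21 bis[(2Z,4S,5S)-4,5-epoxyhex-2-enoyl] peroxide, via free epoxy acid 20 (not isolated)
Conditions: 17, 1 M H3PO4 (1.0 equiv, NaCl-saturated), Et2O, 0 °C, ether layer dried (Na2SO4); added together with DCC (1.05 equiv) to 19 in Et2O, −15 → 0 °C; filter, use as a cold solution
Reagents that add atoms: none
Why: Carbodiimide coupling of a peroxy acid with a carboxylic acid (the DCC synthesis of diacyl peroxides in its two-component form): the acid, freed cold just before use, forms the O-acylisourea, whose acyl group is taken over by the terminal oxygen of the peroxy acid, with no nucleophilic amine present that could isomerise the Z-enoyl groups.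

Step 12
Reactants: 12 4,5-bis(1-ethoxyethoxy)-3,6-bis[4-(1-ethoxyethoxy)phenyl]-2-(trimethylsilyl)phenyl trifluoromethanesulfonate; 21 bis[(2Z,4S,5S)-4,5-epoxyhex-2-enoyl] peroxide (1.5 equiv); 17 lithium (2Z,4S,5S)-4,5-epoxyhex-2-enoate (10 mol %, chain initiator)
Product: 24 4,5-bis(1-ethoxyethoxy)-3,6-bis[4-(1-ethoxyethoxy)phenyl]-1,2-phenylene bis[(2Z,4S,5S)-4,5-epoxyhex-2-enoate], via aryne 22 (not isolated), via aryl potassium 23 (not isolated)
Conditions: KF (3 equiv), 18-crown-6, THF, 0 °C → rt, slow addition of 12 to the other components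
Reagents that add atoms: none
Why: Proposed new method: fluoride strips the trimethylsilyl group of 12 with loss of triflate to give aryne 22, the catalytic carboxylate adds to one aryne carbon, and the ortho-acyloxy aryl anion 23 attacks one oxygen of the weak O–O bond of 21, which forms the second aryl C–O bond and releases a fresh carboxylate that carries the anionic chain. The closest known reaction types are the net insertion of arynes into S–S and I–I bonds, the O-arylation of carboxylates by arynes and the acyloxylation of aryl Grignard reagents by diacyl peroxides. No ring is closed and no stereocentre is made; the epoxide centres and the Z-alkenes of both acyl groups are carried over untouched. Regiochemistry does not arise, since the aryne has a mirror plane through the middle of its triple bond and an aryl group beside each end. The step needs the aryl anion to be acyloxylated faster than it is protonated or shifts the neighbouring acyl group onto carbon, which the excess of 21, the slow addition of 12 and aprotic THF at low temperature are meant to secure. Acetal protection secures chemoselectivity towards fluoride: aryl silyl ethers would be cleaved to phenoxides that add to the aryne or are acylated by 21, whereas the 1-ethoxyethyl ethers are inert.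

Step 13
Reactants: 24 4,5-bis(1-ethoxyethoxy)-3,6-bis[4-(1-ethoxyethoxy)phenyl]-1,2-phenylene bis[(2Z,4S,5S)-4,5-epoxyhex-2-enoate]
Product: 25 4,5-dihydroxy-3,6-bis(4-hydroxyphenyl)-1,2-phenylene bis[(2Z,4S,5S)-4,5-epoxyhex-2-enoate] (the target)
Conditions: PPTS (20 mol %), MeOH/THF (1:1), 0 °C → rt, argon
Reagents that add atoms: none
Why: Acid-catalysed transacetalisation to methanol (acetal deprotection) should free the four phenols under conditions too mild to open the ester-deactivated epoxides or to cleave the aryl esters.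

**Compound list**

1 | 4,5-dibromoveratrole (1,2-dibromo-4,5-dimethoxybenzene) | COc1cc(Br)c(Br)cc1OC | starting material
2 | 1,2-dibromo-3,6-diiodo-4,5-dimethoxybenzene | COc1c(I)c(Br)c(Br)c(I)c1OC | intermediate
3 | 4-methoxyphenylboronic acid | COc1ccc(B(O)O)cc1 | starting material
4 | 1,2-dibromo-4,5-dimethoxy-3,6-bis(4-methoxyphenyl)benzene | COc1ccc(cc1)-c1c(Br)c(Br)c(-c2ccc(OC)cc2)c(OC)c1OC | intermediate
5 | 4,5-dibromo-3,6-bis(4-hydroxyphenyl)benzene-1,2-diol | Oc1ccc(cc1)-c1c(Br)c(Br)c(-c2ccc(O)cc2)c(O)c1O | intermediate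
6 | 1,2-dibromo-4,5-bis(1-ethoxyethoxy)-3,6-bis[4-(1-ethoxyethoxy)phenyl]benzene | CCOC(C)Oc1ccc(cc1)-c1c(Br)c(Br)c(-c2ccc(OC(C)OCC)cc2)c(OC(C)OCC)c1OC(C)OCC | intermediate
7 | {2-bromo-4,5-bis(1-ethoxyethoxy)-3,6-bis[4-(1-ethoxyethoxy)phenyl]phenyl}magnesium chloride (LiCl complex) | Cl[Mg]c1c(Br)c(-c2ccc(OC(C)OCC)cc2)c(OC(C)OCC)c(OC(C)OCC)c1-c1ccc(OC(C)OCC)cc1 | intermediate
8 | dimethyl {2-bromo-4,5-bis(1-ethoxyethoxy)-3,6-bis[4-(1-ethoxyethoxy)phenyl]phenyl}boronate | COB(OC)c1c(Br)c(-c2ccc(OC(C)OCC)cc2)c(OC(C)OCC)c(OC(C)OCC)c1-c1ccc(OC(C)OCC)cc1 | intermediate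
9 | 2-bromo-4,5-bis(1-ethoxyethoxy)-3,6-bis[4-(1-ethoxyethoxy)phenyl]phenol | Oc1c(Br)c(-c2ccc(OC(C)OCC)cc2)c(OC(C)OCC)c(OC(C)OCC)c1-c1ccc(OC(C)OCC)cc1 | intermediate
10 | trimethylsilyl ether of 9 | C[Si](C)(C)Oc1c(Br)c(-c2ccc(OC(C)OCC)cc2)c(OC(C)OCC)c(OC(C)OCC)c1-c1ccc(OC(C)OCC)cc1 | intermediate
11 | lithium 4,5-bis(1-ethoxyethoxy)-3,6-bis[4-(1-ethoxyethoxy)phenyl]-2-(trimethylsilyl)phenoxide | [Li+].[O-]c1c([Si](C)(C)C)c(-c2ccc(OC(C)OCC)cc2)c(OC(C)OCC)c(OC(C)OCC)c1-c1ccc(OC(C)OCC)cc1 | intermediate
12 | 4,5-bis(1-ethoxyethoxy)-3,6-bis[4-(1-ethoxyethoxy)phenyl]-2-(trimethylsilyl)phenyl trifluoromethanesulfonate | C[Si](C)(C)c1c(OS(=O)(=O)C(F)(F)F)c(-c2ccc(OC(C)OCC)cc2)c(OC(C)OCC)c(OC(C)OCC)c1-c1ccc(OC(C)OCC)cc1 | intermediate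
13 | (E)-crotyl alcohol | C/C=C/CO | starting material
14 | [(2S,3S)-3-methyloxiran-2-yl]methanol | C[C@@H]1O[C@H]1CO | intermediate
15 | (2R,3S)-3-methyloxirane-2-carbaldehyde | C[C@@H]1O[C@H]1C=O | intermediate
16 | methyl (2Z,4S,5S)-4,5-epoxyhex-2-enoate | C[C@@H]1O[C@H]1/C=C\C(=O)OC | intermediate
17 | lithium (2Z,4S,5S)-4,5-epoxyhex-2-enoate | C[C@@H]1O[C@H]1/C=C\C(=O)[O-].[Li+] | intermediate
18 | isobutyl carbonic (2Z,4S,5S)-4,5-epoxyhex-2-enoic anhydride | C[C@@H]1O[C@H]1/C=C\C(=O)OC(=O)OCC(C)C | intermediate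
19 | (2Z,4S,5S)-4,5-epoxyhex-2-eneperoxoic acid | C[C@@H]1O[C@H]1/C=C\C(=O)OO | intermediate
20 | (2Z,4S,5S)-4,5-epoxyhex-2-enoic acid | C[C@@H]1O[C@H]1/C=C\C(=O)O | intermediate
21 | bis[(2Z,4S,5S)-4,5-epoxyhex-2-enoyl] peroxide | C[C@@H]1O[C@H]1/C=C\C(=O)OOC(=O)/C=C\[C@@H]1O[C@H]1C | intermediate
22 | 4,5-bis(1-ethoxyethoxy)-3,6-bis[4-(1-ethoxyethoxy)phenyl]benzyne | C1#CC(-c2ccc(OC(C)OCC)cc2)=C(OC(C)OCC)C(OC(C)OCC)=C1-c1ccc(OC(C)OCC)cc1 | intermediate
23 | potassium 2-[(2Z,4S,5S)-4,5-epoxyhex-2-enoyloxy]-4,5-bis(1-ethoxyethoxy)-3,6-bis[4-(1-ethoxyethoxy)phenyl]phenyl (aryl potassium) | C[C@@H]1O[C@H]1/C=C\C(=O)Oc1[c-]c(-c2ccc(OC(C)OCC)cc2)c(OC(C)OCC)c(OC(C)OCC)c1-c1ccc(OC(C)OCC)cc1.[K+] | intermediate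
24 | 4,5-bis(1-ethoxyethoxy)-3,6-bis[4-(1-ethoxyethoxy)phenyl]-1,2-phenylene bis[(2Z,4S,5S)-4,5-epoxyhex-2-enoate] | C[C@@H]1O[C@H]1/C=C\C(=O)Oc1c(OC(=O)/C=C\[C@@H]2O[C@H]2C)c(-c2ccc(OC(C)OCC)cc2)c(OC(C)OCC)c(OC(C)OCC)c1-c1ccc(OC(C)OCC)cc1 | intermediate
25 | 4,5-dihydroxy-3,6-bis(4-hydroxyphenyl)-1,2-phenylene bis[(2Z,4S,5S)-4,5-epoxyhex-2-enoate] (CNP0249450.1) | C[C@@H]1O[C@H]1/C=C\C(=O)Oc1c(OC(=O)/C=C\[C@@H]2O[C@H]2C)c(-c2ccc(O)cc2)c(O)c(O)c1-c1ccc(O)cc1 | target

**Step count and risks**

Total steps: 13. Longest linear sequence: 8 steps (steps 1–6, 12 and 13); the side-chain branch (steps 7–11) joins at step 12.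

Steps most likely to fail:

1. Step 12 (key step). The aryl anion formed after carboxylate addition may be protonated or may shift its neighbouring acyl group onto carbon before it reaches the peroxide, or the carboxylate may add too slowly to the crowded aryne, which is then lost to fluoride or to oligomerisation. The fallback uses known chemistry and sets out from bromophenol 9. Deprotonation and bromine–lithium exchange with n-BuLi (2.2 equiv, THF, −78 °C), borylation with B(OMe)3 and oxidation with H2O2/NaOH should give the catechol 4,5-bis(1-ethoxyethoxy)-3,6-bis[4-(1-ethoxyethoxy)phenyl]benzene-1,2-diol F1, handled under argon. Twofold Steglich esterification of F1 with acid 20, freshly released from 17 (N,N'-diisopropylcarbodiimide, a small amount of 4-(dimethylamino)pyridine, CH2Cl2, −20 °C, to limit Z-to-E isomerisation), returns to the route at 24.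

2. Step 10. Hydroperoxide may attack the carbonate carbonyl of the mixed anhydride and return the acid, may add in conjugate fashion to the activated Z-enoyl group, or the peroxy acid may decompose during extraction and drying. The fallback does without an isolated peroxy acid and sets out from salt 17. The acid 20 is freed cold as in step 11, and two molecules of it are joined with H2O2 (0.5 equiv) and DCC (Et2O, −15 → 0 °C) in the symmetrical carbodiimide peroxide synthesis, in which the peroxy acid exists only in passing. The fallback comes back to the route at peroxide 21 and makes no compound outside the list.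

3. Step 13. Acid may open the vinyl epoxides, either by methanol or by the neighbouring Z-ester carbonyl with lactonisation and loss of the aryl ester, in competition with acetal cleavage. The fallback changes the protecting group to one removed by buffered fluoride and, because aryl silyl ethers do not tolerate the fluoride of the aryne step, brings in the esters by acylation. It sets out from tetraphenol 5 and returns at 25. TIPSOTf and 2,6-lutidine should give 1,2-dibromo-4,5-bis(triisopropylsilyloxy)-3,6-bis[4-(triisopropylsilyloxy)phenyl]benzene F2. Bromine–magnesium exchange, borylation and oxidation (H2O2/AcOH) in the manner of step 5 should give 2-bromo-4,5-bis(triisopropylsilyloxy)-3,6-bis[4-(triisopropylsilyloxy)phenyl]phenol F3. Deprotonation and bromine–lithium exchange with n-BuLi (2.2 equiv), borylation and oxidation should then give the catechol 4,5-bis(triisopropylsilyloxy)-3,6-bis[4-(triisopropylsilyloxy)phenyl]benzene-1,2-diol F4. Twofold carbodiimide esterification with acid 20 should give 4,5-bis(triisopropylsilyloxy)-3,6-bis[4-(triisopropylsilyloxy)phenyl]-1,2-phenylene bis[(2Z,4S,5S)-4,5-epoxyhex-2-enoate] F5, the tetrakis(triisopropylsilyl) ether of the target, and Bu4NF buffered with AcOH (THF, 0 °C) should release 25.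

Further compounds
F1 | step 12 | 4,5-bis(1-ethoxyethoxy)-3,6-bis[4-(1-ethoxyethoxy)phenyl]benzene-1,2-diol | Oc1c(O)c(-c2ccc(OC(C)OCC)cc2)c(OC(C)OCC)c(OC(C)OCC)c1-c1ccc(OC(C)OCC)cc1
F0 | step 10 | none | none
F2 | step 13 | 1,2-dibromo-4,5-bis(triisopropylsilyloxy)-3,6-bis[4-(triisopropylsilyloxy)phenyl]benzene | CC(C)[Si](C(C)C)(C(C)C)Oc1ccc(cc1)-c1c(Br)c(Br)c(-c2ccc(O[Si](C(C)C)(C(C)C)C(C)C)cc2)c(O[Si](C(C)C)(C(C)C)C(C)C)c1O[Si](C(C)C)(C(C)C)C(C)C
F3 | step 13 | 2-bromo-4,5-bis(triisopropylsilyloxy)-3,6-bis[4-(triisopropylsilyloxy)phenyl]phenol | Oc1c(Br)c(-c2ccc(O[Si](C(C)C)(C(C)C)C(C)C)cc2)c(O[Si](C(C)C)(C(C)C)C(C)C)c(O[Si](C(C)C)(C(C)C)C(C)C)c1-c1ccc(O[Si](C(C)C)(C(C)C)C(C)C)cc1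
F4 | step 13 | 4,5-bis(triisopropylsilyloxy)-3,6-bis[4-(triisopropylsilyloxy)phenyl]benzene-1,2-diol | Oc1c(O)c(-c2ccc(O[Si](C(C)C)(C(C)C)C(C)C)cc2)c(O[Si](C(C)C)(C(C)C)C(C)C)c(O[Si](C(C)C)(C(C)C)C(C)C)c1-c1ccc(O[Si](C(C)C)(C(C)C)C(C)C)cc1
F5 | step 13 | 4,5-bis(triisopropylsilyloxy)-3,6-bis[4-(triisopropylsilyloxy)phenyl]-1,2-phenylene bis[(2Z,4S,5S)-4,5-epoxyhex-2-enoate] | C[C@@H]1O[C@H]1/C=C\C(=O)Oc1c(OC(=O)/C=C\[C@@H]2O[C@H]2C)c(-c2ccc(O[Si](C(C)C)(C(C)C)C(C)C)cc2)c(O[Si](C(C)C)(C(C)C)C(C)C)c(O[Si](C(C)C)(C(C)C)C(C)C)c1-c1ccc(O[Si](C(C)C)(C(C)C)C(C)C)cc1
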